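**Plan**
- Retrosynthetic cuts: pyranone O1′–C2′ and C4′–C5′ (to pentan-3-one and a malonyl unit already on the bridge carbon), then C7–CH2 (to an aminomethyl arene and Meldrum's acid), O1–C2 of the dihydrofuran (to an allylic carbonate), and C3a–C3 and C5–acyl (to phloroglucinol).
- Enabling feature: the bridge CH2 on C7 and pyranone C3′ lie ortho to the C6 hydroxyl, so C6–O, C7, CH2, C3′ and C2′ can first be a dihydrocoumarin ring, an aryl malonate whose phenoxide (the later C6 OH) is a built-in leaving group. C5′, C6′, O1′ and both alkyl groups are symmetrical pentan-3-one.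
- Forward order: ring A (benzene) is acylated and C-prenylated, the prenyl terminus is oxidised, ring B (dihydrofuran) is closed, ring C (dihydrocoumarin lactone) is annulated across O6/C7, ring D (pyranone) is closed while ring C opens, and the last silyl ether is removed.
- Stereochemistry: C2 (R) is the only stereocentre; it is set in step 7 by the chiral diphosphine ligand of a palladium-catalysed asymmetric allylic etherification and is not touched afterwards.

Key step: step 12

Assumption: in step 7 the (1R,2R)-ligand is taken to deliver the (2R)-ether, as in closely related closures to 2-isopropenyl-2,3-dihydrobenzofurans; if the sense is the reverse, the (1S,2S)-ligand is used and nothing else changes.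
Locants: the arene core carries 2,3-dihydro-1-benzofuran numbering (O1, C2, C3, C3a, C4 to C7, C7a) throughout; pyranone atoms are primed; "O6" means the oxygen on C6.

**Route**

Step 1
Reactants: 1 phloroglucinol; 2 2-methylpropanoyl chloride
Product: 3 2-methyl-1-(2,4,6-trihydroxyphenyl)propan-1-one
Conditions: AlCl3 (4 equiv), PhNO2/CH2Cl2, rt → 50 °C; aq. HCl
Reagents that add atoms: none
Why: Friedel–Crafts acylation of the very nucleophilic triphenol should stop at the mono-ketone because the first acyl group deactivates the ring.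

Step 2
Reactants: 3 2-methyl-1-(2,4,6-trihydroxyphenyl)propan-1-one; 4 1-bromo-3-methylbut-2-ene
Product: 5 2-methyl-1-[2,4,6-trihydroxy-3-(3-methylbut-2-en-1-yl)phenyl]propan-1-one
Conditions: DBU (1.0 equiv), 4 (1.0 equiv), THF, 0 °C → rt
Reagents that add atoms: none
Why: Base-mediated C-alkylation of the acylphloroglucinol (a vinylogous acid whose delocalised anion reacts at carbon with the soft allylic bromide) should give a single constitutional isomer because the two free ring carbons are equivalent.

Step 3
Reactants: 5 2-methyl-1-[2,4,6-trihydroxy-3-(3-methylbut-2-en-1-yl)phenyl]propan-1-one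
Product: 6 2-(3-methylbut-2-en-1-yl)-4-(2-methylpropanoyl)benzene-1,3,5-triyl triacetate
Conditions: Ac2O, pyridine, 4-(dimethylamino)pyridine (cat.), rt
Reagents that add atoms: acetic anhydride, CC(=O)OC(C)=O
Why: Amine-catalysed O-acetylation masks the three oxidation-prone phenols for the allylic oxidation that follows.

Step 4
Reactants: 6 2-(3-methylbut-2-en-1-yl)-4-(2-methylpropanoyl)benzene-1,3,5-triyl triacetate
Product: 7 2-[(2E)-4-hydroxy-3-methylbut-2-en-1-yl]-4-(2-methylpropanoyl)benzene-1,3,5-triyl triacetate
Conditions: SeO2 (0.3 equiv), t-BuOOH (3 equiv), salicylic acid (cat.), CH2Cl2, rt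
Reagents that add atoms: selenium dioxide, O=[Se]=O (transfers the oxygen; regenerated by tert-butyl hydroperoxide, CC(C)(C)OO)
Why: Riley-type allylic oxidation (ene reaction, then [2,3]-sigmatropic shift) attacks the more substituted alkene terminus and selects the (E)-methyl group, so the (E)-allylic alcohol should form.

Step 5
Reactants: 7 2-[(2E)-4-hydroxy-3-methylbut-2-en-1-yl]-4-(2-methylpropanoyl)benzene-1,3,5-triyl triacetate
Product: 8 2-{(2E)-4-[(methoxycarbonyl)oxy]-3-methylbut-2-en-1-yl}-4-(2-methylpropanoyl)benzene-1,3,5-triyl triacetate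
Conditions: ClCO2Me (1.5 equiv), pyridine, CH2Cl2, 0 °C
Reagents that add atoms: methyl chloroformate, COC(=O)Cl
Why: Acylation of the primary allylic alcohol with the chloroformate installs the carbonate that palladium ionises in step 7.

Step 6
Reactants: 8 2-{(2E)-4-[(methoxycarbonyl)oxy]-3-methylbut-2-en-1-yl}-4-(2-methylpropanoyl)benzene-1,3,5-triyl triacetate
Product: 9 methyl (2E)-2-methyl-4-[2,4,6-trihydroxy-3-(2-methylpropanoyl)phenyl]but-2-en-1-yl carbonate
Conditions: pyrrolidine (3.3 equiv), THF, 0 °C; cold aq. citric acid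
Reagents that add atoms: none
Why: Aminolysis of aryl acetates is much faster than attack on a dialkyl carbonate, so the phenols should be freed with the allylic carbonate intact.

Step 7
Reactants: 9 methyl (2E)-2-methyl-4-[2,4,6-trihydroxy-3-(2-methylpropanoyl)phenyl]but-2-en-1-yl carbonate
Product: 10 1-[(2R)-4,6-dihydroxy-2-(prop-1-en-2-yl)-2,3-dihydro-1-benzofuran-5-yl]-2-methylpropan-1-one
Conditions: Pd2(dba)3·CHCl3 (2.5 mol%), (1R,2R)-N,N′-bis[2-(diphenylphosphino)benzoyl]cyclohexane-1,2-diamine (7.5 mol%), AcOH (1 equiv), CH2Cl2, rt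
Reagents that add atoms: none
Why: In this intramolecular Tsuji–Trost asymmetric allylic etherification, zerovalent palladium ionises the carbonate, the most acidic and non-chelated phenol (para to the ketone) attacks the near allyl terminus in a 5-exo closure, and the chiral ligand pocket selects between the equilibrating diastereomeric allyl complexes to set C2 as (R) and leave the isopropenyl group.

Step 8
Reactants: 10 1-[(2R)-4,6-dihydroxy-2-(prop-1-en-2-yl)-2,3-dihydro-1-benzofuran-5-yl]-2-methylpropan-1-one; 11 N,N-dimethylmethaniminium iodide (Eschenmoser's salt)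
Product: 12 1-{(2R)-7-[(dimethylamino)methyl]-4,6-dihydroxy-2-(prop-1-en-2-yl)-2,3-dihydro-1-benzofuran-5-yl}-2-methylpropan-1-one
Conditions: 11 (1.1 equiv), Et3N (1.1 equiv), CH2Cl2, 0 °C → rt
Reagents that add atoms: none
Why: Mannich aminomethylation by the preformed iminium ion should occur at C7, the only unsubstituted ring carbon, which is activated by three oxygen substituents.

Step 9
Reactants: 12 1-{(2R)-7-[(dimethylamino)methyl]-4,6-dihydroxy-2-(prop-1-en-2-yl)-2,3-dihydro-1-benzofuran-5-yl}-2-methylpropan-1-one; 13 2,2-dimethyl-1,3-dioxane-4,6-dione (Meldrum's acid)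
Product: 16 dihydrocoumarin acid (core of 10 in which O6 and C7 are bridged by C(=O)–CH(CO2H)–CH2; C4 hydroxyl free; both epimers at the lactone α-carbon), via o-quinone methide 14 (not isolated), via benzyl Meldrum's acid adduct 15 (not isolated)
Conditions: 13 (2 equiv), MeCN, 60 °C; cold 0.5 M HCl wash
Reagents that add atoms: none
Why: Thermal loss of dimethylamine gives the o-quinone methide, Michael addition of Meldrum's acid forms the CH2–C bond, and the neighbouring C6 hydroxyl opens the dioxanedione with loss of acetone (6-exo-trig lactonisation), a known o-quinone methide/Meldrum's acid annulation to 2-oxochroman-3-carboxylic acids in which excess Meldrum's acid holds the amine as its salt.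

Step 10
Reactants: 16 dihydrocoumarin acid
Product: 17 tert-butyldimethylsilyl ester of 16 carrying a tert-butyldimethylsilyl ether on O4
Conditions: TBSOTf (2.3 equiv), 2,6-lutidine (3 equiv), CH2Cl2, −40 → 0 °C; non-aqueous work-up
Reagents that add atoms: tert-butyldimethylsilyl trifluoromethanesulfonate, CC(C)(C)[Si](C)(C)OS(=O)(=O)C(F)(F)F
Why: Silylation with a silyl triflate and a hindered pyridine base should convert the carboxylic acid into its silyl ester and the remaining chelated C4 phenol into a silyl ether in one operation.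

Step 11
Reactants: 17 bis-silylated dihydrocoumarin acid
Product: 18 3-chlorocarbonyl dihydrocoumarin with O4 as tert-butyldimethylsilyl ether (both epimers at the lactone α-carbon)
Conditions: (COCl)2 (1.2 equiv), DMF (cat.), CH2Cl2, 0 °C → rt; volatiles removed, used crude
Reagents that add atoms: oxalyl chloride, O=C(Cl)C(=O)Cl
Why: Silyl esters are converted into acid chlorides by oxalyl chloride and catalytic DMF (chloroiminium catalysis) under neutral conditions, which should spare the aryl silyl ether, the isopropenyl group and the allylic aryl ether.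

Step 12
Reactants: 18 3-chlorocarbonyl dihydrocoumarin (O4 silyl ether); 19 pentan-3-one
Product: 23 O4-tert-butyldimethylsilyl ether of the target (C6 hydroxyl free; pyranone 4′-hydroxyl free), via pentan-3-one lithium enolate 20 (not isolated), via aryloxycarbonyl ketene 21 (not isolated), via diketo lactone 22 (not isolated)
Conditions: 19 (3.3 equiv), LiN(SiMe3)2 (3.1 equiv), THF, −78 °C; then 18 in THF, −78 → 0 °C; aq. citric acid
Reagents that add atoms: none
Why: Proposed new method: one equivalent of enolate 20 removes the acidic malonyl proton of 18 and chloride leaves to give ketene 21, a second enolate adds through carbon to the ketene carbon (C4′–C5′) to give the enolate of diketo lactone 22, and the C6′ enolate oxygen then adds to the aryl lactone carbonyl (O1′–C2′, 6-exo-trig) with expulsion of the C6 phenoxide, so ring D closes as ring C opens and the third equivalent of base holds the product as its dianion. The closest known reaction types are the condensation of ketone silyl enol ethers with malonyl dichlorides to 4-hydroxy-2-pyranones, the C-acylation of lithium ketone enolates by acid chlorides to 1,3-diketones, and the base-induced cyclisation of 3,5-dioxo esters to 4-hydroxy-2-pyranones. No stereocentre is formed: the epimeric lactone α-carbon becomes sp2 (C3′), and C2 is remote and not acidic. The step needs carbon rather than oxygen acylation, and any enol ester formed is itself an acyl donor that excess enolate should return to the diketone. Because pentan-3-one is symmetrical, only the 5′-methyl-6′-ethyl pattern can arise, and the lactone is the one acyl group that sits six atoms from the enolate oxygen and carries a 2-acylphenoxide leaving group, so the hindered aryl ketone and the silyl ether should stay untouched. The amine-free, weakly nucleophilic silazane by-product should not intercept the ketene.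

Step 13
Reactants: 23 O4-tert-butyldimethylsilyl ether of the target
Product: 24 target, 3-{[(2R)-4,6-dihydroxy-5-(2-methylpropanoyl)-2-(prop-1-en-2-yl)-2,3-dihydro-1-benzofuran-7-yl]methyl}-6-ethyl-4-hydroxy-5-methyl-2H-pyran-2-one
Conditions: Et3N·3HF, THF, 0 °C → rt
Reagents that add atoms: none
Why: Fluoride-induced cleavage of the aryl silyl ether under buffered, non-basic conditions should free the C4 phenol without affecting the isopropenyl group, the allylic aryl ether or the pyranone.

**Compound list**
1 | phloroglucinol (benzene-1,3,5-triol) | Oc1cc(O)cc(O)c1 | starting material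
2 | 2-methylpropanoyl chloride | CC(C)C(=O)Cl | starting material
3 | 2-methyl-1-(2,4,6-trihydroxyphenyl)propan-1-one | CC(C)C(=O)c1c(O)cc(O)cc1O | intermediate
4 | 1-bromo-3-methylbut-2-ene | CC(C)=CCBr | starting material
5 | 2-methyl-1-[2,4,6-trihydroxy-3-(3-methylbut-2-en-1-yl)phenyl]propan-1-one | CC(C)C(=O)c1c(O)cc(O)c(CC=C(C)C)c1O | intermediate
6 | 2-(3-methylbut-2-en-1-yl)-4-(2-methylpropanoyl)benzene-1,3,5-triyl triacetate | CC(C)C(=O)c1c(OC(C)=O)cc(OC(C)=O)c(CC=C(C)C)c1OC(C)=O | intermediate
7 | 2-[(2E)-4-hydroxy-3-methylbut-2-en-1-yl]-4-(2-methylpropanoyl)benzene-1,3,5-triyl triacetate | CC(C)C(=O)c1c(OC(C)=O)cc(OC(C)=O)c(C/C=C(\C)CO)c1OC(C)=O | intermediate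
8 | 2-{(2E)-4-[(methoxycarbonyl)oxy]-3-methylbut-2-en-1-yl}-4-(2-methylpropanoyl)benzene-1,3,5-triyl triacetate | CC(C)C(=O)c1c(OC(C)=O)cc(OC(C)=O)c(C/C=C(\C)COC(=O)OC)c1OC(C)=O | intermediate
9 | methyl (2E)-2-methyl-4-[2,4,6-trihydroxy-3-(2-methylpropanoyl)phenyl]but-2-en-1-yl carbonate | CC(C)C(=O)c1c(O)cc(O)c(C/C=C(\C)COC(=O)OC)c1O | intermediate
10 | 1-[(2R)-4,6-dihydroxy-2-(prop-1-en-2-yl)-2,3-dihydro-1-benzofuran-5-yl]-2-methylpropan-1-one | C=C(C)[C@H]1Cc2c(O)c(C(=O)C(C)C)c(O)cc2O1 | intermediate
11 | N,N-dimethylmethaniminium iodide (Eschenmoser's salt) | C=[N+](C)C.[I-] | starting material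
12 | 1-{(2R)-7-[(dimethylamino)methyl]-4,6-dihydroxy-2-(prop-1-en-2-yl)-2,3-dihydro-1-benzofuran-5-yl}-2-methylpropan-1-one | C=C(C)[C@H]1Cc2c(O)c(C(=O)C(C)C)c(O)c(CN(C)C)c2O1 | intermediate
13 | 2,2-dimethyl-1,3-dioxane-4,6-dione (Meldrum's acid) | CC1(C)OC(=O)CC(=O)O1 | starting material
14 | o-quinone methide: (2R)-4-hydroxy-7-methylidene-5-(2-methylpropanoyl)-2-(prop-1-en-2-yl)-2,3-dihydro-1-benzofuran-6(7H)-one | C=C(C)[C@H]1CC2=C(O1)C(=C)C(=O)C(C(=O)C(C)C)=C2O | intermediate (not isolated)
15 | 5-{[(2R)-4,6-dihydroxy-5-(2-methylpropanoyl)-2-(prop-1-en-2-yl)-2,3-dihydro-1-benzofuran-7-yl]methyl}-2,2-dimethyl-1,3-dioxane-4,6-dione | C=C(C)[C@H]1Cc2c(O)c(C(=O)C(C)C)c(O)c(CC3C(=O)OC(C)(C)OC3=O)c2O1 | intermediate (not isolated)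
16 | dihydrocoumarin acid: (2R)-core of 10 with O6 and C7 bridged by C(=O)–CH(CO2H)–CH2, C4 hydroxyl free, both epimers at the lactone α-carbon | C=C(C)[C@H]1Cc2c(O)c(C(=O)C(C)C)c3OC(=O)C(C(=O)O)Cc3c2O1 | intermediate
17 | tert-butyldimethylsilyl ester of 16 with O4 as tert-butyldimethylsilyl ether | C=C(C)[C@H]1Cc2c(O[Si](C)(C)C(C)(C)C)c(C(=O)C(C)C)c3OC(=O)C(C(=O)O[Si](C)(C)C(C)(C)C)Cc3c2O1 | intermediate
18 | 3-chlorocarbonyl dihydrocoumarin with O4 as tert-butyldimethylsilyl ether, both epimers at the lactone α-carbon | C=C(C)[C@H]1Cc2c(O[Si](C)(C)C(C)(C)C)c(C(=O)C(C)C)c3OC(=O)C(C(=O)Cl)Cc3c2O1 | intermediate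
19 | pentan-3-one | CCC(=O)CC | starting material
20 | lithium pent-2-en-3-olate (E/Z mixture, geometry without consequence) | CC=C(CC)[O-].[Li+] | intermediate (not isolated)
21 | aryloxycarbonyl ketene derived from 18 by loss of HCl | C=C(C)[C@H]1Cc2c(O[Si](C)(C)C(C)(C)C)c(C(=O)C(C)C)c3OC(=O)C(=C=O)Cc3c2O1 | intermediate (not isolated)
22 | diketo lactone: dihydrocoumarin bearing a 2-methyl-3-oxopentanoyl group on the lactone α-carbon (present as its lithium enolate, drawn neutral) | C=C(C)[C@H]1Cc2c(O[Si](C)(C)C(C)(C)C)c(C(=O)C(C)C)c3OC(=O)C(C(=O)C(C)C(=O)CC)Cc3c2O1 | intermediate (not isolated)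
23 | O4-tert-butyldimethylsilyl ether of the target | C=C(C)[C@H]1Cc2c(O[Si](C)(C)C(C)(C)C)c(C(=O)C(C)C)c(O)c(Cc3c(O)c(C)c(CC)oc3=O)c2O1 | intermediate
24 | 3-{[(2R)-4,6-dihydroxy-5-(2-methylpropanoyl)-2-(prop-1-en-2-yl)-2,3-dihydro-1-benzofuran-7-yl]methyl}-6-ethyl-4-hydroxy-5-methyl-2H-pyran-2-one | C=C(C)[C@H]1Cc2c(O)c(C(=O)C(C)C)c(O)c(Cc3c(O)c(C)c(CC)oc3=O)c2O1 | target

**Step count**
Total: 13 steps. Longest linear sequence: 13 steps, from phloroglucinol 1 to 24; compounds 2, 4, 11, 13 and 19 enter as purchased.

**Steps most likely to fail**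

Step 12 (proposed new method). The enolate may be acylated on oxygen, may only deprotonate the acid chloride so that the ketene oligomerises, or the open-chain diketo lactone may fail to undergo the ring switch. The fallback uses known chemistry and makes the bridge by intermolecular benzylation instead. It sets out from Mannich base 12 and pentan-3-one 19 and comes back to the route at 24. Pentan-3-one is silylated (Me3SiCl, Et3N, NaI, MeCN) to (pent-2-en-3-yloxy)trimethylsilane F1. F1 is condensed with malonyl dichloride (Et2O, −78 °C to rt) to 6-ethyl-4-hydroxy-5-methyl-2H-pyran-2-one F2. Heating 12 with F2 in MeCN generates o-quinone methide 14, which should be intercepted at C3 of the pyranone (Michael addition) to give 24 directly, so steps 9 to 13 are no longer needed.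

Step 7. The two faces of the allyl unit may be poorly discriminated, which would lower the enantiomeric purity at C2, or the hydroxyl between the ketone and the side chain may close the ring in competition with the para hydroxyl. The fallback relies on reagent-controlled epoxidation and opening by a phenoxide. It sets out from triacetate 6 and comes back at 10.
- Shi epoxidation of 6 with 1,2:4,5-di-O-isopropylidene-β-L-erythro-2,3-hexodiulo-2,6-pyranose (the L-fructose-derived ketone), 2KHSO5·KHSO4·K2SO4 and NaHCO3 in MeCN/H2O at 0 °C should give the (S)-epoxide triacetate F3.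
- K2CO3 in MeOH removes the acetates, and the para phenoxide opens the epoxide at its secondary carbon (5-exo, inversion) to the (R)-tertiary alcohol F4.
- Ac2O in pyridine acetylates only the two phenols, giving hydroxy diacetate F5.
- Methyl N-(triethylammoniosulfonyl)carbamate (Burgess reagent, toluene, 60 °C) dehydrates toward a methyl group to the isopropenyl diacetate F6.
- Pyrrolidine in THF at 0 °C frees 10.

Step 9. The malonic half ester may lose CO2 at the temperature needed for amine elimination, or the lactone or the dioxanedione may transfer an acyl group to the liberated dimethylamine. The fallback is a carbonyl condensation at the aldehyde oxidation level with no amine leaving group. It sets out from 10 and comes back at 16. Vilsmeier–Haack formylation (POCl3, DMF, 0 °C; aq. NaOAc) at C7 gives the 7-carbaldehyde F7. Reductive Knoevenagel alkylation of Meldrum's acid 13 with F7 and Hantzsch ester (L-proline cat., EtOH, rt) gives adduct 15, which lactonises to 16 as in the main route.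

**Further compounds**
F1 | step 12 | (pent-2-en-3-yloxy)trimethylsilane | CC=C(CC)O[Si](C)(C)C
F2 | step 12 | 6-ethyl-4-hydroxy-5-methyl-2H-pyran-2-one | CCc1oc(=O)cc(O)c1C
F3 | step 7 | 2-{[(2S)-3,3-dimethyloxiran-2-yl]methyl}-4-(2-methylpropanoyl)benzene-1,3,5-triyl triacetate | CC(C)C(=O)c1c(OC(C)=O)cc(OC(C)=O)c(C[C@@H]2OC2(C)C)c1OC(C)=O
F4 | step 7 | 1-[(2R)-4,6-dihydroxy-2-(2-hydroxypropan-2-yl)-2,3-dihydro-1-benzofuran-5-yl]-2-methylpropan-1-one | CC(C)(O)[C@H]1Cc2c(O)c(C(=O)C(C)C)c(O)cc2O1
F5 | step 7 | (2R)-2-(2-hydroxypropan-2-yl)-5-(2-methylpropanoyl)-2,3-dihydro-1-benzofuran-4,6-diyl diacetate | CC(C)(O)[C@H]1Cc2c(OC(C)=O)c(C(=O)C(C)C)c(OC(C)=O)cc2O1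
F6 | step 7 | (2R)-5-(2-methylpropanoyl)-2-(prop-1-en-2-yl)-2,3-dihydro-1-benzofuran-4,6-diyl diacetate | C=C(C)[C@H]1Cc2c(OC(C)=O)c(C(=O)C(C)C)c(OC(C)=O)cc2O1
F7 | step 9 | (2R)-4,6-dihydroxy-5-(2-methylpropanoyl)-2-(prop-1-en-2-yl)-2,3-dihydro-1-benzofuran-7-carbaldehyde | C=C(C)[C@H]1Cc2c(O)c(C(=O)C(C)C)c(O)c(C=O)c2O1
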